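The plan makes ring A (C4a, C5, C6, C7, C8, C8a) de novo instead of alkylating a phloroglucinol. The key step exploits two features: the alkylated carbon C8 is flanked by the oxygen-bearing carbons C7 and C8a and faces the methoxylated C5 across the ring, and the C8 side chain, up to its tertiary carbinol, is a p-menthane cut open between two ring carbons. A Danheiser benzannulation joins a limonene-derived triisopropylsilyl ynol ether (carbinol as TES ether) to 3-methoxycyclobutenone, creating C8–C8a and C6–C7, closing ring A and leaving its three oxygens differentiated (OH, OTIPS, OMe). The free phenol then steers formylation to C4a; ynone cyclisation and fluoride desilylation finish the flavone without acid.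

Key step: step 8

Remark: the side-chain stereocentre of the target is (R). It is C4 of (4R)-limonene 1,2-oxide, the epoxide of (R)-(+)-limonene, and no bond to it is made or broken. The commercial cis/trans epoxide mixture is acceptable because both epoxide carbons are cleaved in step 1. All phenol protecting groups are silyl, so no acid meets the isopropenyl/phenol/tertiary-alcohol array late in the route.

Step 1
Reactants: 1 (4R)-limonene 1,2-oxide (commercial cis/trans mixture)
Product: 2 (3R)-6-oxo-3-(prop-1-en-2-yl)heptanal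
Conditions: H5IO6, THF/H2O, 0 °C to rt
Reagents that add atoms: water, O
Why: Periodic acid opens the epoxide to the 1,2-diol in situ and cleaves it (Malaprade-type glycol cleavage), so both epoxide diastereomers should converge on one keto-aldehyde while the isopropenyl group and the C–H stereocentre stay untouched.

Step 2
Reactants: 2 (3R)-6-oxo-3-(prop-1-en-2-yl)heptanal
Product: 3 (3R)-6-oxo-3-(prop-1-en-2-yl)heptanoic acid
Conditions: NaClO2, NaH2PO4, 2-methyl-2-butene, t-BuOH/H2O, 0 °C to rt
Reagents that add atoms: sodium chlorite, [Na+].[O-]Cl=O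
Why: Pinnick oxidation converts the aldehyde to the acid under buffered conditions, and the scavenger alkene traps HOCl so that the isopropenyl group and the methyl ketone should survive.

Step 3
Reactants: 3 (3R)-6-oxo-3-(prop-1-en-2-yl)heptanoic acid
Product: 4 methyl (3R)-6-oxo-3-(prop-1-en-2-yl)heptanoate
Conditions: MeI, K2CO3, DMF, rt
Reagents that add atoms: iodomethane, CI
Why: SN2 O-alkylation of the carboxylate gives the methyl ester under conditions too mild to alkylate or condense the methyl ketone.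

Step 4
Reactants: 4 methyl (3R)-6-oxo-3-(prop-1-en-2-yl)heptanoate
Product: 5 methyl (3R)-6-hydroxy-6-methyl-3-(prop-1-en-2-yl)heptanoate
Conditions: MeMgBr (1.1 equiv), THF, −78 °C
Reagents that add atoms: methylmagnesium bromide, C[Mg]Br
Why: Grignard addition is chemoselective for the ketone over the ester at low temperature, and the new carbinol carbon carries two methyl groups and is therefore not stereogenic.

Step 5
Reactants: 5 methyl (3R)-6-hydroxy-6-methyl-3-(prop-1-en-2-yl)heptanoate
Product: 6 methyl (3R)-6-methyl-3-(prop-1-en-2-yl)-6-(triethylsilyloxy)heptanoate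
Conditions: TESOTf, 2,6-lutidine, CH2Cl2, −78 to 0 °C
Reagents that add atoms: triethylsilyl trifluoromethanesulfonate, CC[Si](CC)(CC)OS(=O)(=O)C(F)(F)F
Why: A silyl triflate with a hindered pyridine base silylates the tertiary alcohol, which masks the only protic group before the strongly basic homologation and the ketene chemistry.

Step 6
Reactants: 6 methyl (3R)-6-methyl-3-(prop-1-en-2-yl)-6-(triethylsilyloxy)heptanoate
Product: 9 (4R)-7-methyl-4-(prop-1-en-2-yl)-7-(triethylsilyloxy)-1-(triisopropylsilyloxy)oct-1-yne, via dibromomethyl ketone 7 (not isolated), via lithium ynolate 8 (not isolated)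
Conditions: CH2Br2, LiTMP, THF, −78 °C; then n-BuLi, −78 °C to rt; then TIPSOTf, −78 to 0 °C
Reagents that add atoms: dibromomethane, BrCBr; triisopropylsilyl trifluoromethanesulfonate, CC(C)[Si](OS(=O)(=O)C(F)(F)F)(C(C)C)C(C)C
Why: Kowalski ester homologation: LiCHBr2 acylation gives the dibromoketone enolate, Br/Li exchange triggers the carbenoid 1,2-shift to the ynolate (the ester carbon becomes the chain-bearing alkyne carbon), and the bulky silyl triflate should silylate on oxygen to give the isolable TIPS ynol ether.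

Step 7
Reactants: 10 3-ethoxycyclobut-2-en-1-one
Product: 11 3-methoxycyclobut-2-en-1-one
Conditions: MeOH (solvent), CSA (5 mol %), rt; Et3N, concentrate, repeat once, distil
Reagents that add atoms: methanol, CO
Why: Acid-catalysed alkoxy exchange of a vinylogous ester by addition–elimination at C3, driven by the solvent excess; mild aqueous acid hydrolyses such alkoxycyclobutenones by the same C3 pathway, so ring cleavage at the carbonyl is not expected at room temperature.

Step 8
Reactants: 9 (4R)-7-methyl-4-(prop-1-en-2-yl)-7-(triethylsilyloxy)-1-(triisopropylsilyloxy)oct-1-yne; 11 3-methoxycyclobut-2-en-1-one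
Product: 16 5-methoxy-2-[(2R)-5-methyl-2-(prop-1-en-2-yl)-5-(triethylsilyloxy)hexyl]-3-(triisopropylsilyloxy)phenol, via methoxyvinylketene 12 (not isolated), via vinylcyclobutenone adduct 13 (not isolated), via dienylketene 14 (not isolated), via cyclohexadienone tautomer 15 (not isolated)
Conditions: toluene, 80 to 110 °C, Ar, 11 (1.5 equiv) added slowly
Reagents that add atoms: none
Why: On heating, 11 undergoes reversible 4π electrocyclic opening to methoxyvinylketene 12, whose ketene C=C adds [2+2] to ynol ether 9 to give 13, a second 4π opening gives dienylketene 14, and 6π electrocyclisation followed by enolisation of 15 should deliver phenol 16. This is the Danheiser benzannulation in its siloxyalkyne variant, the reaction type that makes 2-alkylresorcinol monosilyl ethers from ester-derived ynol ethers and 3-substituted cyclobutenones. Ring A is closed by the thermal disrotatory 6π electrocyclisation, which re-forms the C4a–C8a bond that was the cleaved σ-bond of 11, so the net new skeletal bonds are C8–C8a and C6–C7 from the [2+2] step. No stereocentre is created, and the limonene-derived centre, β to the alkyne and non-enolisable, cannot epimerise under neutral thermal conditions. The step needs the [2+2] regiochemistry that joins the chain-bearing alkyne carbon to the ketene carbonyl carbon, and the polarisation of the ynol ether, nucleophilic at exactly that carbon, secures it and places C8 between the two oxygenated carbons and para to OMe. It also needs chemoselectivity for the alkyne over the isopropenyl group and over O-acylation of the product phenol, which the far higher ketenophilicity of the siloxyalkyne and the slow addition of 11 should provide.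

Step 9
Reactants: 16 5-methoxy-2-[(2R)-5-methyl-2-(prop-1-en-2-yl)-5-(triethylsilyloxy)hexyl]-3-(triisopropylsilyloxy)phenol
Product: 18 2-hydroxy-6-methoxy-3-[(2R)-5-methyl-2-(prop-1-en-2-yl)-5-(triethylsilyloxy)hexyl]-4-(triisopropylsilyloxy)benzaldehyde, via salicyl alcohol 17 (not isolated)
Conditions: MgCl2, Et3N, (CH2O)n, MeCN, reflux
Reagents that add atoms: paraformaldehyde (as formaldehyde), C=O
Why: Casnati–Skattebøl ortho-formylation: the magnesium phenoxide delivers formaldehyde only to the carbon ortho to the free OH (C4a, the one open ortho position), a second formaldehyde oxidises the salicyl alcohol by Oppenauer-type hydride transfer, and C6, which has no adjacent free OH, should stay untouched in this non-acidic medium.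

Step 10
Reactants: 19 2,4-dihydroxybenzaldehyde
Product: 20 2,4-bis(triisopropylsilyloxy)benzaldehyde
Conditions: TIPSOTf, 2,6-lutidine, CH2Cl2, 0 °C to rt
Reagents that add atoms: triisopropylsilyl trifluoromethanesulfonate, CC(C)[Si](OS(=O)(=O)C(F)(F)F)(C(C)C)C(C)C
Why: The silyl triflate silylates both phenols, including the hydrogen-bonded 2-OH, and gives B-ring protection that leaves with fluoride at the end.

Step 11
Reactants: 20 2,4-bis(triisopropylsilyloxy)benzaldehyde
Product: 21 1-ethynyl-2,4-bis(triisopropylsilyloxy)benzene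
Conditions: TMSCHN2, LDA, THF, −78 °C to rt
Reagents that add atoms: (trimethylsilyl)diazomethane, C[Si](C)(C)C=[N+]=[N-]
Why: Colvin rearrangement: lithiated TMS-diazomethane adds to the aldehyde, Peterson elimination and loss of N2 give an alkylidene carbene whose 1,2-hydrogen shift gives the terminal alkyne, and the methoxide-free conditions should leave the aryl silyl ethers intact.

Step 12
Reactants: 18 2-hydroxy-6-methoxy-3-[(2R)-5-methyl-2-(prop-1-en-2-yl)-5-(triethylsilyloxy)hexyl]-4-(triisopropylsilyloxy)benzaldehyde; 21 1-ethynyl-2,4-bis(triisopropylsilyloxy)benzene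
Product: 23 2-{3-[2,4-bis(triisopropylsilyloxy)phenyl]-1-hydroxyprop-2-yn-1-yl}-3-methoxy-6-[(2R)-5-methyl-2-(prop-1-en-2-yl)-5-(triethylsilyloxy)hexyl]-5-(triisopropylsilyloxy)phenol (mixture of carbinol epimers), via lithium acetylide 22 (not isolated)
Conditions: 21 (2.5 equiv), n-BuLi (2.4 equiv), THF, −78 °C; then 18, −78 to 0 °C; pH 7 buffer
Reagents that add atoms: none
Why: 1,2-Addition of a lithium acetylide to the aldehyde, with the first equivalent consumed as the phenoxide and the excess alkyne recoverable; the new carbinol centre is formed without control and is erased by the oxidation in step 13.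

Step 13
Reactants: 23 2-{3-[2,4-bis(triisopropylsilyloxy)phenyl]-1-hydroxyprop-2-yn-1-yl}-3-methoxy-6-[(2R)-5-methyl-2-(prop-1-en-2-yl)-5-(triethylsilyloxy)hexyl]-5-(triisopropylsilyloxy)phenol
Product: 24 3-[2,4-bis(triisopropylsilyloxy)phenyl]-1-{2-hydroxy-6-methoxy-3-[(2R)-5-methyl-2-(prop-1-en-2-yl)-5-(triethylsilyloxy)hexyl]-4-(triisopropylsilyloxy)phenyl}prop-2-yn-1-one
Conditions: activated MnO2 (excess), CH2Cl2, rt
Reagents that add atoms: none
Why: Manganese dioxide oxidises the doubly activated (benzylic and propargylic) alcohol selectively and under neutral conditions, which should spare the free phenol, the isolated alkene and the silyl ethers.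

Step 14
Reactants: 24 3-[2,4-bis(triisopropylsilyloxy)phenyl]-1-{2-hydroxy-6-methoxy-3-[(2R)-5-methyl-2-(prop-1-en-2-yl)-5-(triethylsilyloxy)hexyl]-4-(triisopropylsilyloxy)phenyl}prop-2-yn-1-one
Product: 25 2-[2,4-bis(triisopropylsilyloxy)phenyl]-5-methoxy-8-[(2R)-5-methyl-2-(prop-1-en-2-yl)-5-(triethylsilyloxy)hexyl]-7-(triisopropylsilyloxy)-4H-chromen-4-one
Conditions: K2CO3, acetone, rt to 50 °C
Reagents that add atoms: none
Why: Base-mediated 6-endo-dig oxa-Michael cyclisation of an o-hydroxyaryl ynone, which in an aprotic medium should close the 4-pyranone (O1–C2 bond) in preference to the 5-exo aurone and needs no acid.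

Step 15
Reactants: 25 2-[2,4-bis(triisopropylsilyloxy)phenyl]-5-methoxy-8-[(2R)-5-methyl-2-(prop-1-en-2-yl)-5-(triethylsilyloxy)hexyl]-7-(triisopropylsilyloxy)-4H-chromen-4-one
Product: 26 2-(2,4-dihydroxyphenyl)-7-hydroxy-8-[(2R)-5-hydroxy-5-methyl-2-(prop-1-en-2-yl)hexyl]-5-methoxy-4H-chromen-4-one
Conditions: TBAF (excess), THF, 0 to 40 °C; aqueous work-up at pH 6–7
Reagents that add atoms: none
Why: Fluoride-mediated desilylation should cleave the three aryl TIPS ethers and the tertiary TES ether in one operation without acid, so the isopropenyl group cannot cyclise onto the 7-OH and the tertiary alcohol cannot eliminate.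

Compound list
1 | (4R)-limonene 1,2-oxide [(4R)-1-methyl-4-(prop-1-en-2-yl)-7-oxabicyclo[4.1.0]heptane], cis/trans mixture at the epoxide carbons | CC12OC1C[C@@H](CC2)C(C)=C | starting material
2 | (3R)-6-oxo-3-(prop-1-en-2-yl)heptanal | C=C(C)[C@H](CCC(C)=O)CC=O | intermediate
3 | (3R)-6-oxo-3-(prop-1-en-2-yl)heptanoic acid | C=C(C)[C@H](CCC(C)=O)CC(=O)O | intermediate
4 | methyl (3R)-6-oxo-3-(prop-1-en-2-yl)heptanoate | C=C(C)[C@H](CCC(C)=O)CC(=O)OC | intermediate
5 | methyl (3R)-6-hydroxy-6-methyl-3-(prop-1-en-2-yl)heptanoate | C=C(C)[C@H](CCC(C)(C)O)CC(=O)OC | intermediate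
6 | methyl (3R)-6-methyl-3-(prop-1-en-2-yl)-6-(triethylsilyloxy)heptanoate | C=C(C)[C@H](CCC(C)(C)O[Si](CC)(CC)CC)CC(=O)OC | intermediate
7 | (4R)-1,1-dibromo-7-methyl-4-(prop-1-en-2-yl)-7-(triethylsilyloxy)octan-2-one (present as its lithium enolate) | C=C(C)[C@H](CCC(C)(C)O[Si](CC)(CC)CC)CC(=O)C(Br)Br | intermediate (not isolated)
8 | lithium (4R)-7-methyl-4-(prop-1-en-2-yl)-7-(triethylsilyloxy)oct-1-yn-1-olate | C=C(C)[C@H](CCC(C)(C)O[Si](CC)(CC)CC)CC#C[O-].[Li+] | intermediate (not isolated)
9 | (4R)-7-methyl-4-(prop-1-en-2-yl)-7-(triethylsilyloxy)-1-(triisopropylsilyloxy)oct-1-yne | C=C(C)[C@H](CCC(C)(C)O[Si](CC)(CC)CC)CC#CO[Si](C(C)C)(C(C)C)C(C)C | intermediate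
10 | 3-ethoxycyclobut-2-en-1-one | CCOC1=CC(=O)C1 | starting material
11 | 3-methoxycyclobut-2-en-1-one | COC1=CC(=O)C1 | intermediate
12 | 3-methoxybuta-1,3-dien-1-one (methoxyvinylketene) | C=C(OC)C=C=O | intermediate (not isolated)
13 | 4-(1-methoxyethenyl)-2-[(2R)-5-methyl-2-(prop-1-en-2-yl)-5-(triethylsilyloxy)hexyl]-3-(triisopropylsilyloxy)cyclobut-2-en-1-one (ring CH epimers) | C=C(C)[C@H](CCC(C)(C)O[Si](CC)(CC)CC)CC1=C(O[Si](C(C)C)(C(C)C)C(C)C)C(C(OC)=C)C1=O | intermediate (not isolated)
14 | 5-methoxy-2-[(2R)-5-methyl-2-(prop-1-en-2-yl)-5-(triethylsilyloxy)hexyl]-3-(triisopropylsilyloxy)hexa-1,3,5-trien-1-one, isomer with ketene carbon and methoxyvinyl group cis on the central double bond | C=C(C)[C@H](CCC(C)(C)O[Si](CC)(CC)CC)CC(=C=O)/C(O[Si](C(C)C)(C(C)C)C(C)C)=C\C(OC)=C | intermediate (not isolated)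
15 | 5-methoxy-2-[(2R)-5-methyl-2-(prop-1-en-2-yl)-5-(triethylsilyloxy)hexyl]-3-(triisopropylsilyloxy)cyclohexa-2,4-dien-1-one | C=C(C)[C@H](CCC(C)(C)O[Si](CC)(CC)CC)CC1=C(O[Si](C(C)C)(C(C)C)C(C)C)C=C(OC)CC1=O | intermediate (not isolated)
16 | 5-methoxy-2-[(2R)-5-methyl-2-(prop-1-en-2-yl)-5-(triethylsilyloxy)hexyl]-3-(triisopropylsilyloxy)phenol | C=C(C)[C@H](CCC(C)(C)O[Si](CC)(CC)CC)Cc1c(O)cc(OC)cc1O[Si](C(C)C)(C(C)C)C(C)C | intermediate
17 | 2-(hydroxymethyl)-3-methoxy-6-[(2R)-5-methyl-2-(prop-1-en-2-yl)-5-(triethylsilyloxy)hexyl]-5-(triisopropylsilyloxy)phenol | C=C(C)[C@H](CCC(C)(C)O[Si](CC)(CC)CC)Cc1c(O)c(CO)c(OC)cc1O[Si](C(C)C)(C(C)C)C(C)C | intermediate (not isolated)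
18 | 2-hydroxy-6-methoxy-3-[(2R)-5-methyl-2-(prop-1-en-2-yl)-5-(triethylsilyloxy)hexyl]-4-(triisopropylsilyloxy)benzaldehyde | C=C(C)[C@H](CCC(C)(C)O[Si](CC)(CC)CC)Cc1c(O)c(C=O)c(OC)cc1O[Si](C(C)C)(C(C)C)C(C)C | intermediate
19 | 2,4-dihydroxybenzaldehyde | O=Cc1ccc(O)cc1O | starting material
20 | 2,4-bis(triisopropylsilyloxy)benzaldehyde | O=Cc1ccc(O[Si](C(C)C)(C(C)C)C(C)C)cc1O[Si](C(C)C)(C(C)C)C(C)C | intermediate
21 | 1-ethynyl-2,4-bis(triisopropylsilyloxy)benzene | C#Cc1ccc(O[Si](C(C)C)(C(C)C)C(C)C)cc1O[Si](C(C)C)(C(C)C)C(C)C | intermediate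
22 | lithium [2,4-bis(triisopropylsilyloxy)phenyl]acetylide | [Li]C#Cc1ccc(O[Si](C(C)C)(C(C)C)C(C)C)cc1O[Si](C(C)C)(C(C)C)C(C)C | intermediate (not isolated)
23 | 2-{3-[2,4-bis(triisopropylsilyloxy)phenyl]-1-hydroxyprop-2-yn-1-yl}-3-methoxy-6-[(2R)-5-methyl-2-(prop-1-en-2-yl)-5-(triethylsilyloxy)hexyl]-5-(triisopropylsilyloxy)phenol (carbinol epimers) | C=C(C)[C@H](CCC(C)(C)O[Si](CC)(CC)CC)Cc1c(O)c(C(O)C#Cc2ccc(O[Si](C(C)C)(C(C)C)C(C)C)cc2O[Si](C(C)C)(C(C)C)C(C)C)c(OC)cc1O[Si](C(C)C)(C(C)C)C(C)C | intermediate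
24 | 3-[2,4-bis(triisopropylsilyloxy)phenyl]-1-{2-hydroxy-6-methoxy-3-[(2R)-5-methyl-2-(prop-1-en-2-yl)-5-(triethylsilyloxy)hexyl]-4-(triisopropylsilyloxy)phenyl}prop-2-yn-1-one | C=C(C)[C@H](CCC(C)(C)O[Si](CC)(CC)CC)Cc1c(O)c(C(=O)C#Cc2ccc(O[Si](C(C)C)(C(C)C)C(C)C)cc2O[Si](C(C)C)(C(C)C)C(C)C)c(OC)cc1O[Si](C(C)C)(C(C)C)C(C)C | intermediate
25 | 2-[2,4-bis(triisopropylsilyloxy)phenyl]-5-methoxy-8-[(2R)-5-methyl-2-(prop-1-en-2-yl)-5-(triethylsilyloxy)hexyl]-7-(triisopropylsilyloxy)-4H-chromen-4-one | C=C(C)[C@H](CCC(C)(C)O[Si](CC)(CC)CC)Cc1c(O[Si](C(C)C)(C(C)C)C(C)C)cc(OC)c2c(=O)cc(-c3ccc(O[Si](C(C)C)(C(C)C)C(C)C)cc3O[Si](C(C)C)(C(C)C)C(C)C)oc12 | intermediate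
26 | 2-(2,4-dihydroxyphenyl)-7-hydroxy-8-[(2R)-5-hydroxy-5-methyl-2-(prop-1-en-2-yl)hexyl]-5-methoxy-4H-chromen-4-one | C=C(C)[C@H](CCC(C)(C)O)Cc1c(O)cc(OC)c2c(=O)cc(-c3ccc(O)cc3O)oc12 | target

Total step count: 15.
Longest linear sequence: 12 steps (steps 1–6, 8, 9, 12–15).

Steps most likely to fail

Step 8. The thermal opening of 11 may need a temperature at which the ynol ether isomerises to a silylketene, or the vinylketene may be lost to dimerisation or to acylation of the product phenol. The fallback sets out from 9 and comes back at 16; it makes the same ketene 12 at room temperature by photochemical Wolff rearrangement. Commercial 3,3-dimethoxybutan-2-one (CC(=O)C(C)(OC)OC) would lose methanol on distillation from catalytic TsOH to give 3-methoxybut-3-en-2-one F1. Its lithium enolate (LiHMDS, THF, −78 °C) would be trifluoroacetylated with CF3CO2CH2CF3 to 1,1,1-trifluoro-5-methoxyhex-5-ene-2,4-dione F2. Detrifluoroacetylative diazo transfer (MsN3, Et3N, H2O, MeCN) would then give 1-diazo-3-methoxybut-3-en-2-one F3. Irradiation of F3 with 9 (CH2Cl2, Pyrex-filtered mercury lamp, rt), followed by brief warming to finish the electrocyclic steps, should lead through 12–15 to 16.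

Step 6. The carbenoid rearrangement to the ynolate may be incomplete, or silylation may occur on carbon, or the ynol ether may decompose during isolation. The fallback sets out from 6 and comes back at 9; it reaches the ynolate by oxygenation of an acetylide instead of ester homologation. DIBAL-H (CH2Cl2, −78 °C) would reduce 6 to (3R)-6-methyl-3-(prop-1-en-2-yl)-6-(triethylsilyloxy)heptanal F4. Ohira–Bestmann homologation (dimethyl (1-diazo-2-oxopropyl)phosphonate, K2CO3, MeOH) would give (4R)-7-methyl-4-(prop-1-en-2-yl)-7-(triethylsilyloxy)oct-1-yne F5. n-BuLi (THF, −78 °C) would form lithium (4R)-7-methyl-4-(prop-1-en-2-yl)-7-(triethylsilyloxy)oct-1-yn-1-ide F6. Lithium tert-butyl peroxide (t-BuOOH, LiHMDS, −78 to 0 °C) would oxidise F6 to the same ynolate 8, and TIPSOTf would then give 9.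

Step 12. Addition to the phenoxide-deactivated, doubly ortho-substituted aldehyde may be sluggish and waste the convergent alkyne, and the electron-rich benzylic alcohol may ionise on work-up. The fallback sets out from 18 and comes back at 23; it forms the aryl–alkyne bond by cross-coupling. Ethynylmagnesium bromide (large excess, THF, 0 °C to rt) would add to 18 to give 2-(1-hydroxyprop-2-yn-1-yl)-3-methoxy-6-[(2R)-5-methyl-2-(prop-1-en-2-yl)-5-(triethylsilyloxy)hexyl]-5-(triisopropylsilyloxy)phenol F7. Commercial 4-iodoresorcinol (Oc1ccc(I)c(O)c1) would be silylated (TIPSOTf, 2,6-lutidine, CH2Cl2) to 1-iodo-2,4-bis(triisopropylsilyloxy)benzene F8. Sonogashira coupling of F7 with F8 (Pd(PPh3)2Cl2, CuI, Et3N, THF, rt) should give 23.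

Further compounds
F1 | step 8 | 3-methoxybut-3-en-2-one | C=C(OC)C(C)=O
F2 | step 8 | 1,1,1-trifluoro-5-methoxyhex-5-ene-2,4-dione | C=C(OC)C(=O)CC(=O)C(F)(F)F
F3 | step 8 | 1-diazo-3-methoxybut-3-en-2-one | C=C(OC)C(=O)C=[N+]=[N-]
F4 | step 6 | (3R)-6-methyl-3-(prop-1-en-2-yl)-6-(triethylsilyloxy)heptanal | C=C(C)[C@H](CCC(C)(C)O[Si](CC)(CC)CC)CC=O
F5 | step 6 | (4R)-7-methyl-4-(prop-1-en-2-yl)-7-(triethylsilyloxy)oct-1-yne | C=C(C)[C@H](CCC(C)(C)O[Si](CC)(CC)CC)CC#C
F6 | step 6 | lithium (4R)-7-methyl-4-(prop-1-en-2-yl)-7-(triethylsilyloxy)oct-1-yn-1-ide | C=C(C)[C@H](CCC(C)(C)O[Si](CC)(CC)CC)CC#C[Li]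
F7 | step 12 | 2-(1-hydroxyprop-2-yn-1-yl)-3-methoxy-6-[(2R)-5-methyl-2-(prop-1-en-2-yl)-5-(triethylsilyloxy)hexyl]-5-(triisopropylsilyloxy)phenol (carbinol epimers) | C=C(C)[C@H](CCC(C)(C)O[Si](CC)(CC)CC)Cc1c(O)c(C(O)C#C)c(OC)cc1O[Si](C(C)C)(C(C)C)C(C)C
F8 | step 12 | 1-iodo-2,4-bis(triisopropylsilyloxy)benzene | Ic1ccc(O[Si](C(C)C)(C(C)C)C(C)C)cc1O[Si](C(C)C)(C(C)C)C(C)C
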